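## Structural features

The target is a lignan of the 2-aryl-3-(acyloxymethyl)-4-benzyloxolane type. One oxolane ring (O1, C2, C3, C4, C5) carries the catechol ring A directly on C2, the acetoxymethyl carbon C3' on C3 and, through the methylene C4', the guaiacyl ring B on C4; C5 is an unsubstituted CH2 next to oxygen. C2 (S), C3 (R) and C4 (R) are three contiguous stereocentres: ring A and C3' are trans, C3' and C4' are cis, so one cis pair is built into the ring and cannot be reached by equilibrating C3 or C4. The fragile parts are the free catechol (air, base), the primary acetate (base, hydride, nucleophiles) and the C2–O1 bond, a benzylic ether para to an oxygen substituent that ionises under acid and can be hydrogenolysed. This lability makes C2 the one correctable centre, because 2,3-trans is the more stable arrangement, but a C2 cation can also be captured by ring B to give an aryltetralin. The real difficulty is therefore the absolute configuration and cis relation of C3 and C4, together with keeping the two oxygenated arenes distinct. The key step uses two features: C2–O1–C5 is the C–O–C unit of a carbonyl ylide built from the ring A aldehyde and a CH2 terminus, and C3–C4 with its cis substituents is a Z-alkene whose C3' carbon, at the carbonyl oxidation level, both activates the alkene and anchors a chiral Lewis acid.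

## Logic of the disconnections

18 ⇒ 17. The three aryl O–CH2Ph bonds are cut last. Benzyl ethers are inert to fluoride (silyl ethers are not), to hydride and to acylation (esters are not), and their removal is neutral, so the acetate is not endangered. The gain is that every intermediate is a neutral, non-phenolic, air-stable compound. The demand is that reductive cleavage stops before the benzylic C2–O1 bond is attacked.

17 ⇒ 16. The ester C–O bond at C3' is cut. The acetate would not survive the hydride step that creates C3'–OH, so it is introduced afterwards. The gain is the removal of the only base-labile group from the earlier steps. The demand is small, since 16 has a single hydroxyl.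

16 ⇒ 15. The CH2OH at C3' is traced back to an acyl group on the oxazolidinone nitrogen. The carbonyl at C3' is what makes the alkene a dipolarophile and gives a chiral Lewis acid two-point binding. The gain is that C3' serves as activating group and then becomes the required carbon without any C–C change. The demand is reductive cleavage at the exocyclic carbonyl without epimerising C3.

15 ⇒ 4 + 12. C2–C3 and C4–C5 are cut. This is the only cut that removes the ring, two skeletal bonds and all three stereocentres at once, and it divides the molecule into two fragments that each carry one arene, so ring A and ring B never have to be told apart. The demands are regiocontrol, one alkene face, retention of the Z geometry, exo approach, and ylide generation that tolerates the Lewis acid.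

4 ⇒ 3 ⇒ 1 + 2. The C–Cl bond and then the two acetal C–O bonds are cut. 4 is too labile to store or purify, so it is traced to 3, a stable symmetric acetal from which an acyl chloride removes one alkoxy group; 1, 2 and the acyl chloride cannot simply be mixed, because 2 would be acylated. The gain is a purifiable, storable precursor, and 1 and 2 are both catalogue compounds. The demand is strictly anhydrous handling and immediate use of 4.

12 ⇒ 8 + 11. The Cα=Cβ double bond is cut. A Z-selective phosphonate olefination that brings the imide ready-made avoids activating a Z-acid with acidic γ-hydrogens. The gain is two simple fragments and one step. The demand is kinetic Z-selectivity and the absence of excess base, since the γ-CH2 of 12 is benzylic and vinylogous to the imide.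

8 ⇒ 6 ⇒ 5. The terminal C=C bond (one carbon lost) and the phenol O–benzyl bond are cut. The allyl chain of 5 contains the two carbons needed plus one. The gain is a bulk starting material. The demand is oxidation of the alkene and not the arene, and prompt use of the enolisable aldehyde.

11 ⇒ 10 ⇒ 9. The P–C bond and the N–acyl bond are cut. Both forward steps are simple substitutions on bulk chemicals. The demand is mono-substitution at each stage.

## Other disconnections considered

Alternative 1: The cuts are C2–C3 and C4–C4'. The lithiated dithiane A3 (a masked acyl anion made from 1) would add to the β-carbon of butenolide A2 anti to the menthyloxy group, and the lactone enolate would be benzylated by bromide A4 anti to the new substituent. This gives the trans,trans lactone A1, whose two new centres map onto C3 and C4 of the target; the trans lactone becomes the cis pair once the ring is re-formed through C2.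
- In favour: every operation is of an established polar type, and control rests on a crystalline chiral-pool acetal auxiliary. On predictability of the C3/C4 configuration this plan is the better one.
- Against: the lactone of A1 is not the ring of the target. The carbonyl must be reduced to C5 and the acetal carbon to C3', the dithiane unmasked with thiophilic or oxidative reagents beside electron-rich arenes, the ketone reduced, and O1–C2 closed through a benzylic cation, where capture by ring B threatens. The auxiliary is stoichiometric and lost.
- Comparison: the structural gain of the key step is smaller (two bonds, two centres, no target ring, against two bonds, three centres and the ring). The mechanism is stepwise and safer. About six or seven operations follow the key step against three, so the sequence would be some three to four steps longer. Acetylation and hydrogenolysis at the end are the same in both plans, so they are equal there.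

Alternative 2: The cut is the single bond O1–C2. Oxidation of the only free phenol of diol A5 (para to the benzylic carbon of ring A) with Ag2O or DDQ would give a quinone methide. The C5 hydroxyl adds to it 5-exo-trig with rearomatisation to give A6; the other hydroxyl could only close a four-membered ring.
- In favour: the step is of a known, biomimetic type and needs no catalyst control, and C2 should come out trans to the C3 substituent. In precedent and operational simplicity this key step is better than the chosen one.
- Against: it forms one C–O bond and one stereocentre, so the hard part, the C3/C4 pair with two different benzyl groups, is pushed back into the synthesis of A5. Ring A needs two different oxygen functions (free 4-OH, protected 3-OH), which costs a regioselective protection sequence. Oxidants of this strength can attack other electron-rich benzylic positions. A6 has a free phenol beside the primary alcohol to be acetylated.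
- Comparison: the chosen plan is far more convergent. Alternative 2 is ahead in mechanistic safety and behind in step economy by an estimated five or more steps. Both rely on the same preference for the 2,3-trans ring, so they are equal on C2.

Alternative 3: The cut is C3–C4, with the hydrogen at C4' added in the same step. Cp2TiCl (trivalent titanium, from Cp2TiCl2 and zinc) would open the terminal epoxide of A7 to the secondary radical at C3, which cyclises 5-exo-trig onto the cinnamyl double bond. The benzylic radical is reduced by a second equivalent and protonated, giving A8, which is the same compound as 16.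
- In favour: the reaction type is established for oxolanes of this substitution pattern. The C3' alcohol appears directly, so one step fewer follows the key step. A chair-like transition state with the C2 aryl group pseudo-equatorial should favour the 2,3-trans/3,4-cis arrangement. In precedent it is the better plan.
- Against: all stereocontrol is relayed from C2, which must first be made enantiopure. Radical closures of this kind are rarely fully selective at C4, where an epimer could not be corrected. Etherification of an epoxy alcohol under base risks Payne rearrangement. Premature reduction of the C3 radical leads to deoxygenation. Titanium is needed in more than stoichiometric amount.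
- Comparison: step counts are about equal, since A7 would itself need about seven operations (vinyl addition to 1, asymmetric epoxidation with kinetic resolution, some three steps to the ring B allylic partner, etherification). The chosen plan takes the C3/C4 relation from alkene geometry through a concerted step, which is the stronger structural argument, and pays for it with an untested combination of reagents.

Key step: step 8

Assumption: the sense of induction of the nickel–bis(oxazoline) complex on a Z-enoyl imide cannot be fixed with certainty; the ligand enantiomer in step 8 is the one that proves to leave the Cα-Re/Cβ-Re face open.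

Remark: the configuration at C3 is the same in 15 and in 16–18; the descriptor changes from S to R only because the CIP rank of the C3 substituent changes on reduction.

## Route

Step 1
Reactants: 1 3,4-bis(benzyloxy)benzaldehyde; 2 (trimethylsilyl)methanol
Product: 3 1,2-bis(benzyloxy)-4-{bis[(trimethylsilyl)methoxy]methyl}benzene
Conditions: 2 (2.5 equiv), TsOH·H2O (2 mol%), toluene, reflux, Dean–Stark trap; Et3N quench
Reagents that add atoms: none
Why: Acid-catalysed acetalisation driven by azeotropic removal of water; the benzyl ethers and C–Si bonds are inert to catalytic acid, and the symmetric acetal is the storable form of the ylide precursor.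

Step 2
Reactants: 3 1,2-bis(benzyloxy)-4-{bis[(trimethylsilyl)methoxy]methyl}benzene
Product: 4 chloro[3,4-bis(benzyloxy)phenyl]methyl (trimethylsilyl)methyl ether (racemic, used crude at once)
Conditions: AcCl (1.1 equiv), SOCl2 (1 mol%), CH2Cl2, 0 °C to rt; volatiles removed in vacuo
Reagents that add atoms: acetyl chloride, CC(=O)Cl
Why: Acetal-to-α-chloro ether exchange with an acyl chloride: one silylmethoxy group is O-acylated and leaves as its acetate, and chloride captures the aryl-stabilised oxocarbenium ion. The electron-rich arene makes ionisation easy, so no Lewis acid is needed.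

Step 3
Reactants: 5 eugenol (4-allyl-2-methoxyphenol)
Product: 6 4-allyl-1-(benzyloxy)-2-methoxybenzene
Conditions: BnBr, K2CO3, acetone, reflux
Reagents that add atoms: benzyl bromide, BrCc1ccccc1
Why: Williamson ether synthesis on the phenoxide; carbonate is too weak a base to move the allyl double bond into conjugation.

Step 4
Reactants: 6 4-allyl-1-(benzyloxy)-2-methoxybenzene
Product: 8 (4-benzyloxy-3-methoxyphenyl)acetaldehyde, via ozonide 7 (not isolated)
Conditions: O3, CH2Cl2, −78 °C (stopped at first excess); then PPh3, −78 °C to rt
Reagents that add atoms: ozone, [O-][O+]=O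
Why: Ozonolysis with reductive work-up; the terminal alkene reacts far faster than the dialkoxyarene, and the phosphine reduces the ozonide to the aldehyde under neutral conditions. The enolisable aldehyde is used without storage.

Step 5
Reactants: 9 oxazolidin-2-one
Product: 10 3-(bromoacetyl)oxazolidin-2-one
Conditions: n-BuLi, THF, −78 °C; then added to BrCH2COBr, THF, −78 to 0 °C
Reagents that add atoms: bromoacetyl bromide, BrCC(Br)=O
Why: N-acylation of the lithiated carbamate; the acyl bromide end reacts much faster than the CH2Br end at low temperature, and inverse addition suppresses N-alkylation of the product.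

Step 6
Reactants: 10 3-(bromoacetyl)oxazolidin-2-one
Product: 11 3-[2-(diphenoxyphosphoryl)acetyl]oxazolidin-2-one
Conditions: (PhO)2P(O)H, Et3N, CH2Cl2, 0 °C to rt
Reagents that add atoms: diphenyl phosphite, O=[PH](Oc1ccccc1)Oc1ccccc1
Why: Michaelis–Becker reaction: the amine-generated phosphite anion displaces the activated α-bromide through phosphorus, giving a phosphonate with the electron-poor aryloxy groups that Z-selective olefination requires.

Step 7
Reactants: 8 (4-benzyloxy-3-methoxyphenyl)acetaldehyde; 11 3-[2-(diphenoxyphosphoryl)acetyl]oxazolidin-2-one
Product: 12 3-[(Z)-4-(4-benzyloxy-3-methoxyphenyl)but-2-enoyl]oxazolidin-2-one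
Conditions: 11 (1.2 equiv), NaH (1.1 equiv), THF, 0 °C; then 8, −78 to −40 °C; aq NH4Cl at −40 °C
Reagents that add atoms: none
Why: Horner–Wadsworth–Emmons olefination in its Z-selective diaryl phosphonate variant: the aryloxy groups make collapse of the first-formed syn adduct faster than its equilibration, so the kinetic Z-alkene should result. Low temperature and the absence of excess base protect the enolisable aldehyde and the acidic γ-CH2 of 12.

Step 8
Reactants: 4 chloro[3,4-bis(benzyloxy)phenyl]methyl (trimethylsilyl)methyl ether; 12 3-[(Z)-4-(4-benzyloxy-3-methoxyphenyl)but-2-enoyl]oxazolidin-2-one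
Product: 15 3-{[(2S,3S,4R)-2-[3,4-bis(benzyloxy)phenyl]-4-(4-benzyloxy-3-methoxybenzyl)oxolan-3-yl]carbonyl}oxazolidin-2-one, via oxocarbenium chloride 13 (not isolated), via carbonyl ylide 14 (not isolated)
Conditions: Ni(ClO4)2·6H2O (20 mol%), chiral 4,6-dibenzofurandiyl-2,2'-bis(4-phenyloxazoline) (22 mol%, the enantiomer that gives the 2S,3S,4R adduct), 4 Å MS, CH2Cl2, rt, 2 h; 12, then CsF (4 equiv) and 4 (2 equiv, added over 6 h in CH2Cl2–MeCN), −20 °C
Reagents that add atoms: none
Why: Proposed new method: chloride leaves 4 to give the aryl-stabilised oxocarbenium chloride 13, fluoride removes the silyl group to release the non-stabilised carbonyl ylide 14, and 14 adds across the Cα=Cβ bond of 12 held as a two-point chelate on the cationic divalent nickel–bis(oxazoline) complex; the closest known reaction types are the fluoride-induced 1,3-elimination of α-chloroalkyl silylmethyl ethers with [3+2] capture by acrylates and the chiral Lewis acid-controlled cycloaddition of diazo-derived carbonyl ylides to 3-enoyl oxazolidin-2-ones, which are combined here for the first time. The oxolane is closed by one concerted, asynchronous [3+2] cycloaddition (four π electrons of the ylide, two of the alkene), suprafacial on both partners, with C4–C5 forming slightly ahead of C2–C3. Regioselectivity is needed and comes from the larger HOMO coefficient on the unsubstituted CH2 terminus of 14 meeting the larger LUMO coefficient at Cβ of the chelated imide, so the acyl carbon ends next to the aryl-bearing C2. The cis relation of C3 and C4 is the Z geometry of 12 copied by the suprafacial addition. Their absolute configuration is controlled by the ligand, whose phenyl groups should close the Cα-Si face so that the ylide adds to the Cα-Re/Cβ-Re face. C2 is controlled by the exo approach of the ylide in its extended form (aryl anti to the CH2 terminus), which keeps the aryl group clear of the nickel-bound acyl group and gives the 2,3-trans adduct. The catalysed path must outrun the uncatalysed one and the ylide must be trapped before it dimerises, which slow addition of 4, CsF of low solubility in CH2Cl2 (precipitating CsCl and keeping free halide off nickel) and the LUMO lowering by chelation are meant to secure.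

Step 9
Reactants: 15 3-{[(2S,3S,4R)-2-[3,4-bis(benzyloxy)phenyl]-4-(4-benzyloxy-3-methoxybenzyl)oxolan-3-yl]carbonyl}oxazolidin-2-one
Product: 16 [(2S,3R,4R)-2-[3,4-bis(benzyloxy)phenyl]-4-(4-benzyloxy-3-methoxybenzyl)oxolan-3-yl]methanol
Conditions: LiBH4, MeOH (1 equiv), THF, 0 °C
Reagents that add atoms: none
Why: Reductive cleavage of an N-acyl oxazolidinone: hydride attacks the exocyclic carbonyl, the oxazolidinone leaves and the acyl carbon is reduced to CH2OH. The ethers are untouched, and at 0 °C C3 should keep its configuration.

Step 10
Reactants: 16 [(2S,3R,4R)-2-[3,4-bis(benzyloxy)phenyl]-4-(4-benzyloxy-3-methoxybenzyl)oxolan-3-yl]methanol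
Product: 17 [(2S,3R,4R)-2-[3,4-bis(benzyloxy)phenyl]-4-(4-benzyloxy-3-methoxybenzyl)oxolan-3-yl]methyl acetate
Conditions: Ac2O, pyridine, DMAP (cat.), CH2Cl2, 0 °C to rt
Reagents that add atoms: acetic anhydride, CC(=O)OC(C)=O
Why: Nucleophile-catalysed acetylation of the only free hydroxyl; the conditions are non-acidic, so the benzylic C2–O1 bond is not ionised.

Step 11
Reactants: 17 [(2S,3R,4R)-2-[3,4-bis(benzyloxy)phenyl]-4-(4-benzyloxy-3-methoxybenzyl)oxolan-3-yl]methyl acetate
Product: 18 [(2S,3R,4R)-2-(3,4-dihydroxyphenyl)-4-(4-hydroxy-3-methoxybenzyl)oxolan-3-yl]methyl acetate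
Conditions: H2 (1 atm), 10% Pd/C, EtOAc, rt, stopped after three equivalents of H2; work-up under argon
Reagents that add atoms: none
Why: Hydrogenolysis of three aryl benzyl ethers, whose phenoxide leaving groups make them far more reactive than the ring C2–O1 bond with its alkoxide leaving group. The neutral aprotic solvent leaves the acetate and all three stereocentres untouched.

## Compound list

1 | 3,4-bis(benzyloxy)benzaldehyde | O=Cc1ccc(OCc2ccccc2)c(OCc2ccccc2)c1 | starting material
2 | (trimethylsilyl)methanol | C[Si](C)(C)CO | starting material
3 | 1,2-bis(benzyloxy)-4-{bis[(trimethylsilyl)methoxy]methyl}benzene | C[Si](C)(C)COC(OC[Si](C)(C)C)c1ccc(OCc2ccccc2)c(OCc2ccccc2)c1 | intermediate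
4 | chloro[3,4-bis(benzyloxy)phenyl]methyl (trimethylsilyl)methyl ether (racemic) | C[Si](C)(C)COC(Cl)c1ccc(OCc2ccccc2)c(OCc2ccccc2)c1 | intermediate
5 | eugenol (4-allyl-2-methoxyphenol) | C=CCc1ccc(O)c(OC)c1 | starting material
6 | 4-allyl-1-(benzyloxy)-2-methoxybenzene | C=CCc1ccc(OCc2ccccc2)c(OC)c1 | intermediate
7 | 3-[(4-benzyloxy-3-methoxyphenyl)methyl]-1,2,4-trioxolane (racemic ozonide, not isolated) | COc1cc(CC2OCOO2)ccc1OCc1ccccc1 | intermediate
8 | (4-benzyloxy-3-methoxyphenyl)acetaldehyde | O=CCc1ccc(OCc2ccccc2)c(OC)c1 | intermediate
9 | oxazolidin-2-one | O=C1NCCO1 | starting material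
10 | 3-(bromoacetyl)oxazolidin-2-one | O=C1OCCN1C(=O)CBr | intermediate
11 | 3-[2-(diphenoxyphosphoryl)acetyl]oxazolidin-2-one | O=C1OCCN1C(=O)CP(=O)(Oc1ccccc1)Oc1ccccc1 | intermediate
12 | 3-[(Z)-4-(4-benzyloxy-3-methoxyphenyl)but-2-enoyl]oxazolidin-2-one | O=C1OCCN1C(=O)/C=C\Cc1ccc(OCc2ccccc2)c(OC)c1 | intermediate
13 | {[3,4-bis(benzyloxy)phenyl]methylidene}[(trimethylsilyl)methyl]oxonium chloride (not isolated) | C[Si](C)(C)C[O+]=Cc1ccc(OCc2ccccc2)c(OCc2ccccc2)c1.[Cl-] | intermediate
14 | {[3,4-bis(benzyloxy)phenyl]methylidene}oxoniomethanide, the carbonyl ylide of 1 with a CH2 terminus, extended form with the aryl group anti to CH2 (not isolated) | [CH2-]/[O+]=C/c1ccc(OCc2ccccc2)c(OCc2ccccc2)c1 | intermediate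
15 | 3-{[(2S,3S,4R)-2-[3,4-bis(benzyloxy)phenyl]-4-(4-benzyloxy-3-methoxybenzyl)oxolan-3-yl]carbonyl}oxazolidin-2-one | COc1cc(C[C@H]2CO[C@H](c3ccc(OCc4ccccc4)c(OCc4ccccc4)c3)[C@H]2C(=O)N2CCOC2=O)ccc1OCc1ccccc1 | intermediate
16 | [(2S,3R,4R)-2-[3,4-bis(benzyloxy)phenyl]-4-(4-benzyloxy-3-methoxybenzyl)oxolan-3-yl]methanol | COc1cc(C[C@H]2CO[C@H](c3ccc(OCc4ccccc4)c(OCc4ccccc4)c3)[C@H]2CO)ccc1OCc1ccccc1 | intermediate
17 | [(2S,3R,4R)-2-[3,4-bis(benzyloxy)phenyl]-4-(4-benzyloxy-3-methoxybenzyl)oxolan-3-yl]methyl acetate | COc1cc(C[C@H]2CO[C@H](c3ccc(OCc4ccccc4)c(OCc4ccccc4)c3)[C@H]2COC(C)=O)ccc1OCc1ccccc1 | intermediate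
18 | [(2S,3R,4R)-2-(3,4-dihydroxyphenyl)-4-(4-hydroxy-3-methoxybenzyl)oxolan-3-yl]methyl acetate | COc1cc(C[C@H]2CO[C@H](c3ccc(O)c(O)c3)[C@H]2COC(C)=O)ccc1O | target

## Step count and least certain steps

Total step count: 11. Longest linear sequence: 7 steps (5 to 18 through steps 3, 4, 7, 8, 9, 10 and 11; the branch from 9 is equally long).

Step 8 (key step, new method). Several processes can fail.
- Fluoride or chloride may bind nickel, so the uncatalysed addition takes over and face control is lost.
- The Z substituent crowds the metal-bound acyl oxygen in the planar s-cis chelate, so the chelate may twist, which would cost both activation and face discrimination.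
- Fluoride may remove a γ-proton of the chelated imide, leading to Z/E isomerisation or deconjugation towards the styrene and thus loss of the 3,4-cis relation or of reactivity.
- 4 may be hydrolysed by residual water or may lose the silylmethyl group to chloride before the ylide forms.
- The ylide may dimerise.
- An endo approach would invert C2.

The fallback uses known reaction types only, with face control moved to a covalent auxiliary and C2 to equilibration. It sets out from 8 and 4 and returns at 16. Commercial (S)-4-benzyl-3-(chloroacetyl)oxazolidin-2-one, (PhO)2P(O)H and Et3N in CH2Cl2 give (S)-4-benzyl-3-[2-(diphenoxyphosphoryl)acetyl]oxazolidin-2-one F1. Olefination of 8 with F1 under the conditions of step 7 gives (S)-4-benzyl-3-[(Z)-4-(4-benzyloxy-3-methoxyphenyl)but-2-enoyl]oxazolidin-2-one F2. F2, 4 and CsF in MeCN at room temperature without any Lewis acid, the established way of adding such ylides to electron-poor alkenes, should give the 3,4-cis adducts as chromatographically separable diastereomers. The pair formed on the Cα-Re face is collected: the 2,3-trans adduct (S)-4-benzyl-3-{[(2S,3S,4R)-2-[3,4-bis(benzyloxy)phenyl]-4-(4-benzyloxy-3-methoxybenzyl)oxolan-3-yl]carbonyl}oxazolidin-2-one F3 and its C2 epimer (S)-4-benzyl-3-{[(2R,3S,4R)-2-[3,4-bis(benzyloxy)phenyl]-4-(4-benzyloxy-3-methoxybenzyl)oxolan-3-yl]carbonyl}oxazolidin-2-one F4. LiBH4 as in step 9 converts F3 into 16 and F4 into [(2R,3R,4R)-2-[3,4-bis(benzyloxy)phenyl]-4-(4-benzyloxy-3-methoxybenzyl)oxolan-3-yl]methanol F5. A catalytic amount of camphorsulfonic acid in CH2Cl2 at 0 °C equilibrates F5 to 16 by reversible ionisation of the C2–O1 bond towards the less crowded 2,3-trans ring. The exposure is kept short because the same cation can be trapped by ring B. The same treatment would rescue a catalytic run that proved endo-selective, which would pass through F5 after step 9.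

Step 4. Ozone may attack the electron-rich dialkoxyarene, and the enolisable arylacetaldehyde may self-condense or oxidise in air during work-up. Fallback from 6, returning at 8: OsO4 (cat.) with N-methylmorpholine N-oxide in acetone–water gives the racemic diol 3-(4-benzyloxy-3-methoxyphenyl)propane-1,2-diol F6. NaIO4 on wet silica in CH2Cl2 then cleaves F6 to 8 under neutral, peroxide-free conditions.

Step 7. Z-selectivity may erode if the adduct equilibrates before elimination, and base may remove the γ-proton and destroy the Z-enoyl geometry. Fallback from 8, returning at 12: Still–Gennari olefination with commercial methyl bis(2,2,2-trifluoroethyl)phosphonoacetate (KHMDS, 18-crown-6, THF, −78 °C) gives methyl (Z)-4-(4-benzyloxy-3-methoxyphenyl)but-2-enoate F7. Me3SnOH in 1,2-dichloroethane hydrolyses F7 without strong base to (Z)-4-(4-benzyloxy-3-methoxyphenyl)but-2-enoic acid F8. F8 is activated with PivCl and Et3N at −20 °C and coupled with 9 in the presence of LiCl to give 12.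

Step 9. Hydride may attack the ring carbonyl of the hindered imide, opening the oxazolidinone instead of releasing it, and the basic reagent may epimerise C3. Fallback from 15, returning at 16: LiOH and H2O2 in THF–water at 0 °C, where hydroperoxide is selective for the exocyclic carbonyl, give (2S,3S,4R)-2-[3,4-bis(benzyloxy)phenyl]-4-(4-benzyloxy-3-methoxybenzyl)oxolane-3-carboxylic acid F9. BH3·SMe2 in THF then reduces F9 to 16.

Step 11. The benzylic C2–O1 bond may be hydrogenolysed once the para-oxygen is unmasked, opening the oxolane, and the catechol may oxidise in air. Fallback from 17, returning at 18: non-reductive debenzylation with BCl3 and pentamethylbenzene as cation scavenger in CH2Cl2, held at −78 °C so that the Lewis acid does not ionise the C2–O1 bond, which should leave the acetate and the methyl ether alone. No new isolated compound is involved.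

## Further compounds

F1 | step 8 | (S)-4-benzyl-3-[2-(diphenoxyphosphoryl)acetyl]oxazolidin-2-one | O=C1OC[C@H](Cc2ccccc2)N1C(=O)CP(=O)(Oc1ccccc1)Oc1ccccc1
F2 | step 8 | (S)-4-benzyl-3-[(Z)-4-(4-benzyloxy-3-methoxyphenyl)but-2-enoyl]oxazolidin-2-one | O=C1OC[C@H](Cc2ccccc2)N1C(=O)/C=C\Cc1ccc(OCc2ccccc2)c(OC)c1
F3 | step 8 | (S)-4-benzyl-3-{[(2S,3S,4R)-2-[3,4-bis(benzyloxy)phenyl]-4-(4-benzyloxy-3-methoxybenzyl)oxolan-3-yl]carbonyl}oxazolidin-2-one | COc1cc(C[C@H]2CO[C@H](c3ccc(OCc4ccccc4)c(OCc4ccccc4)c3)[C@H]2C(=O)N2[C@@H](Cc3ccccc3)COC2=O)ccc1OCc1ccccc1
F4 | step 8 | (S)-4-benzyl-3-{[(2R,3S,4R)-2-[3,4-bis(benzyloxy)phenyl]-4-(4-benzyloxy-3-methoxybenzyl)oxolan-3-yl]carbonyl}oxazolidin-2-one | COc1cc(C[C@H]2CO[C@@H](c3ccc(OCc4ccccc4)c(OCc4ccccc4)c3)[C@H]2C(=O)N2[C@@H](Cc3ccccc3)COC2=O)ccc1OCc1ccccc1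
F5 | step 8 | [(2R,3R,4R)-2-[3,4-bis(benzyloxy)phenyl]-4-(4-benzyloxy-3-methoxybenzyl)oxolan-3-yl]methanol | COc1cc(C[C@H]2CO[C@@H](c3ccc(OCc4ccccc4)c(OCc4ccccc4)c3)[C@H]2CO)ccc1OCc1ccccc1
F6 | step 4 | 3-(4-benzyloxy-3-methoxyphenyl)propane-1,2-diol (racemic) | OCC(O)Cc1ccc(OCc2ccccc2)c(OC)c1
F7 | step 7 | methyl (Z)-4-(4-benzyloxy-3-methoxyphenyl)but-2-enoate | COC(=O)/C=C\Cc1ccc(OCc2ccccc2)c(OC)c1
F8 | step 7 | (Z)-4-(4-benzyloxy-3-methoxyphenyl)but-2-enoic acid | OC(=O)/C=C\Cc1ccc(OCc2ccccc2)c(OC)c1
F9 | step 9 | (2S,3S,4R)-2-[3,4-bis(benzyloxy)phenyl]-4-(4-benzyloxy-3-methoxybenzyl)oxolane-3-carboxylic acid | COc1cc(C[C@H]2CO[C@H](c3ccc(OCc4ccccc4)c(OCc4ccccc4)c3)[C@H]2C(=O)O)ccc1OCc1ccccc1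
F0 | step 11 | none | none
A1 | alternative 1 | (3R,4R,5R)-3-(4-benzyloxy-3-methoxybenzyl)-4-{2-[3,4-bis(benzyloxy)phenyl]-1,3-dithian-2-yl}-5-{[(1R,2S,5R)-2-isopropyl-5-methylcyclohexyl]oxy}oxolan-2-one | COc1cc(C[C@H]2C(=O)O[C@@H](O[C@@H]3C[C@H](C)CC[C@H]3C(C)C)[C@@H]2C2(c3ccc(OCc4ccccc4)c(OCc4ccccc4)c3)SCCCS2)ccc1OCc1ccccc1
A2 | alternative 1 | (5R)-5-{[(1R,2S,5R)-2-isopropyl-5-methylcyclohexyl]oxy}furan-2(5H)-one | O=C1O[C@@H](O[C@@H]2C[C@H](C)CC[C@H]2C(C)C)C=C1
A3 | alternative 1 | 2-[3,4-bis(benzyloxy)phenyl]-1,3-dithiane | C1CSC(SC1)c1ccc(OCc2ccccc2)c(OCc2ccccc2)c1
A4 | alternative 1 | 1-(benzyloxy)-4-(bromomethyl)-2-methoxybenzene | COc1cc(CBr)ccc1OCc1ccccc1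
A5 | alternative 2 | (2R,3R)-2-(3-benzyloxy-4-hydroxybenzyl)-3-(4-benzyloxy-3-methoxybenzyl)butane-1,4-diol | COc1cc(C[C@@H](CO)[C@H](CO)Cc2ccc(O)c(OCc3ccccc3)c2)ccc1OCc1ccccc1
A6 | alternative 2 | 2-(benzyloxy)-4-[(2S,3R,4R)-4-(4-benzyloxy-3-methoxybenzyl)-3-(hydroxymethyl)oxolan-2-yl]phenol | COc1cc(C[C@H]2CO[C@H](c3ccc(O)c(OCc4ccccc4)c3)[C@H]2CO)ccc1OCc1ccccc1
A7 | alternative 3 | (2R)-2-[(R)-[3,4-bis(benzyloxy)phenyl]{[(E)-3-(4-benzyloxy-3-methoxyphenyl)prop-2-en-1-yl]oxy}methyl]oxirane (the epimer at the oxirane carbon would serve equally) | COc1cc(/C=C/CO[C@H](c2ccc(OCc3ccccc3)c(OCc3ccccc3)c2)[C@H]2CO2)ccc1OCc1ccccc1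
A8 | alternative 3 | [(2S,3R,4R)-2-[3,4-bis(benzyloxy)phenyl]-4-(4-benzyloxy-3-methoxybenzyl)oxolan-3-yl]methanol (identical with 16) | COc1cc(C[C@H]2CO[C@H](c3ccc(OCc4ccccc4)c(OCc4ccccc4)c3)[C@H]2CO)ccc1OCc1ccccc1
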